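The target in the ochre flask, which is the flask asked about, climbs for tens of hours and then stops, so I treat it as a relaxation toward a plateau P∞ and ask how far it has got by the asked time T.

| flask | starting material | second substrate | free enzyme | temperature | remark | time |
|---|---|---|---|---|---|---|
| ochre | 40 mM | 80 mM | 20 µM | 5 °C | the very flask that is asked about, followed so far |  |
| blue | 40 mM | 160 mM | 20 µM | 5 °C | run made earlier |  |
| flask | 40 mM | 80.0 mM | 20 µM | 5 °C |  | 8.0 d |

| run | time / h | target / % |
|---|---|---|
| ochre | 10.0 | 3 |
| ochre | 20.0 | 7 |
| ochre | 30.0 | 11 |
| ochre | 60.0 | 16 |
| ochre | 120 | 14 |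
| blue | 0.667 | 1 |
| blue | 2.00 | 3 |
| blue | 3.00 | 4 |
| blue | 5.00 | 1 |
| blue | 8.00 | 2 |

(scatter of a reading: 2 percentage points)

- additions leave the volume as it is
- the earlier runs were read with a standard deviation of 2 percentage points
- the earlier runs do not show what temperature does; that part of a forecast is a guess

- gamma: change nothing and wait 15 d more
- alpha: at 8.0 d take out 90% of the first product then present, then wait 15 d
- delta: at 8.0 d add free enzyme, 100% of the amount charged, then wait 15 d
- eta: at 8.0 d add second substrate, 100% of the amount charged, then wait 15 d
- theta: at 8.0 d raise the temperature by 10 K, then wait 15 d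

- target, in percent of the starting material first charged, at 8.0 d
- the remedy with the largest gain of target, or "none" below 2 percentage points (gamma / alpha / delta / eta / theta / none)
- target present, in percent of the starting material first charged, after delta
- target present, in percent of the starting material first charged, after eta

I take P∞ as the mean of the last two ochre readings, and I first pretend that the climb is straight up to the reading P at t = 30.0 h:

P∞ = 15.0%

τ′ = t·P∞/P = 40.9 h

The gap left at T is then P∞·e^(−T/τ′) = 0.14 percentage points, so I commit to a target near 15.0% and to no useful gain from waiting. The blue run ends at 8.00 h, sooner than τ′, so with a scatter of 2 points its readings show no plateau to me.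

The weak link is τ′, because the curve bends: put back as an exponential approach, τ′ gives 7.80% at t against the reading of 11%. So I go round once more and solve for the gap itself:

τ = t / ln[P∞/(P∞ − P)] = 22.7 h

This stopping time τ, in which the target's gap to its plateau shrinks by a factor e, fits 8.46 times into T, which leaves a gap of 0.0032 points, less than the 2 points that counts. The readings are of target, so whether fresh enzyme helps stays open for me.

The forecast gives 14.5%, names delta as best with 27% after it and 14.5% after eta, and holds that “the enzyme is essentially dead”.

The flask gives 18.2% at T, best none, 18.3% after delta and 18.2% after eta.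

    free enzyme → unfolded enzyme (k = 1.50 × 10⁻⁶ /s, Ea = 262 kJ/mol)
    starting material + free enzyme ⇌ first complex (K = 11.0 /M, k = 210 /M/s, Ea = 42.0 kJ/mol, ΔH = −45.0 kJ/mol)
    first complex → loaded enzyme + first product (k = 0.0280 /s, Ea = 74.0 kJ/mol)
    second substrate + loaded enzyme ⇌ second complex (K = 16.0 /M, k = 2.50 /M/s, Ea = 54.0 kJ/mol, ΔH = −53.0 kJ/mol)
    second complex → free enzyme + target (k = 0.0110 /s, Ea = 79.0 kJ/mol)
    2 second complex → spent catalyst (k = 1.70 /M/s, Ea = 49.0 kJ/mol)
    starting material + second substrate → uncatalysed product (k = 1.60 × 10⁻⁴ /M/s, Ea = 79.0 kJ/mol)
    (constants at 5 °C)

For target this flask has come to rest: the gap reckoned with τ was 0.0032 points, the flask gains 0.026 points on waiting, and at ten times the time it still stands at 18.3%. The catalyst does not rest: free enzyme stands at 27.8% after 192 h and at 0% after 1920 h, and unfolded enzyme stands at 38.2% after 192 h and at 66.2% after 1920 h. With τ carried unchanged to the neighbour charged with 100 mM of starting material, e^(−T/τ) gives 0.0212% of the target's gap left at T, but at T that neighbour holds 21% of its starting material unbound, with its second substrate, the limiting reagent there, down to 1.1% of its charge.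

The readings stem from a simulated flask with made-up constants.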